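**Conventions and one assumption.** Flavan numbering is used: O1, C2 (carries ring B), C3 (carries OH), C4 (carries ring D), C4a–C8a (ring A, C7–OH); ring C is the pyran ring and ring D is the resorcinol ring with the styryl arm. ArA = 4-(benzyloxy)-2-bromophenyl (ring A, bromine on the future C8a). ArD = 2,4-bis(benzyloxy)-6-[(E)-2-(3,4-bis(benzyloxy)phenyl)ethenyl]phenyl. "Diol boronate" = (4S,5S)-4,5-dicyclohexyl-1,3,2-dioxaborolan-2-yl.

Assumption on the chemistry: the (S,S)-diol is taken to give the (αR)-α-chloro boronic ester (Cl > C > B), the mirror image of the usual (R,R) → (αS) outcome. If the sense were the reverse, the (R,R)-diol would be used throughout.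

Bromine outranks oxygen, so the future C4 is labelled S in every open-chain intermediate and R in 22 and 23. The C3 label also switches with its neighbours. The geometry at both centres is unchanged throughout. Compounds 1, 3, 6, 7, 9 and 17 are taken as purchasable.

## Analysis of the target

The target 23 is a 4-aryl-flavan-3-ol: a chromane whose benzo ring (ring A) carries C7–OH, with a 4-hydroxyphenyl group (ring B) at C2, a hydroxyl at C3 and ring D at C4. Ring D is a resorcinol that bears an (E)-3,4-dihydroxystyryl arm ortho to its bond to C4. C2, C3 and C4 are contiguous stereocentres, all R: ring B and the C3 oxygen are cis, the C3 oxygen and ring D are trans. C2 and C4 are both benzylic, and C4 carries two ortho-substituted aryl groups next to the oxygenated C3, so it is very crowded. The sensitive groups are six phenols (one catechol), the electron-rich stilbene and the benzylic O1–C2 bond. The stilbene rules out hydrogenolysis and tolerates little acid or electrophile; the O1–C2 bond can ionise and epimerise C2. The 2,3-cis relation is not what cationic or conjugate ring closures at C2 tend to give, so it must be set under firm control. The strategy rests on the chain C4–C3–C2: each carbon carries hydrogen plus one group that can enter as a nucleophile (ring A at C4, oxygen at C3, ring B at C2), and C4 carries ring D as well. Each carbon can therefore be made as the α-carbon of a boronic ester under control of one chiral diol. O1 is then attached to C2 through boron and to C8a through a bromide on ring A.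

## Retrosynthetic reasoning

**23 ⇒ 22.** The seven O–benzyl bonds are cut last. Benzyl ethers survive organolithium and Grignard reagents, alkoxide, alkaline peroxide and hot carbonate. Because of the stilbene they must leave without hydrogen, which a boron Lewis acid with a cation trap at low temperature can do.

**22 ⇒ 21.** Ring C is opened at O1–C8a, not at O1–C2. The C2–O bond then already exists with fixed configuration, and no substitution at the ionisable benzylic C2 is needed. The forward reaction is an intramolecular copper-catalysed O-arylation of the C2 alcohol by the ortho bromide of ring A.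

**21 ⇒ 20.** The C2–O bond is traced back to a C2–B bond, which oxidises with retention. This makes C2 a carbon that can be assembled by boron chemistry.

**20 ⇒ 16 + 17 (through 18 and 19).** C2–C3 and C2–ring B are cut at the same carbon. That carbon comes from dichloromethane: it is inserted between boron and C3 of 16, and ring B then enters as the Grignard reagent 19 made from 17. The cut is made here because the diol on boron, not the crowded C3/C4 neighbourhood, then fixes C2. The forward step must insert into a hindered α-alkoxy boronic ester and make the aryl group migrate without loss of the β-benzyloxy group.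

**16 ⇒ 14 (through 15).** C3–C4 and C3–O are cut in the same way: a one-carbon insertion into the C4–B bond of 14, then benzyloxide as the nucleophile. This puts the C3 oxygen in place already protected.

**14 ⇒ 5 + 8 + 10 (through 11, 12 and 13).** C4–ring D and C4–ring A are cut; C4 is the dichloromethyl carbon of 8. With the (S,S)-diol, ring D must reach boron first and ring A must come second for C4 to match the target. The aryllithium 11 and reagent 8 are used instead of a ring-D boronic ester plus LiCHCl2. This gives the same ate complex while avoiding a separate, crowded 2,6-disubstituted aryl boronic ester and an attack of LiCHCl2 on its boron. Ring A arrives as Grignard reagent 13 with its bromine in place.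

**Building blocks.** The stilbene of 5 is cut at C=C (olefination of 2 with phosphonate 4, which fixes the E geometry). Bromine is placed on 1 before olefination, when only one activated arene is present. 4 comes from 3, 8 from 6 and 7, and 10 from 9.

## Alternatives that were turned down

**Alternative 1:** O1–C8a is formed by oxygen insertion. A peracid Baeyer–Villiger reaction on the enantioenriched indanone A1 moves the aryl carbon from carbon to oxygen and gives the dihydrocoumarin A2.
- For it: the C4 centre of A1 can be set by well-established catalytic asymmetric chemistry, and aryl migration keeps it. No labile benzylic chloride such as 12 is involved. On the C4 centre this alternative is stronger than the chosen route.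
- Against it: A2 has neither ring B, nor the C3 oxygen, nor the stilbene. The stilbene must be postponed behind a bromine placeholder because the peracid would attack it. C2 and C3 then have to be built on the lactone by substrate control (enolate hydroxylation, aryl addition to the lactone carbonyl, reductive removal of the anomeric oxygen). The last of these must deliver the 2,3-cis isomer, which is not assured. The migrating aryl carbon is meta to the benzyloxy group, so migration of the methylene group can compete.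
- Comparison: the chosen route builds C2 with its aryl group and sets all three centres by one reagent-controlled operation repeated three times, with the stilbene present from the start. Fewer steps follow the key step.

**Alternative 2:** C3–C4 and O1–C2 are formed in one annulation. Base releases the ortho-quinone methide A4 from the racemic sulfone A3. Aldehyde A5, activated as its enamine by a chiral secondary amine catalyst, adds to C4 and O1 closes on the aldehyde carbon to give the lactol A6.
- For it: two bonds, ring C and the C3/C4 pair form in one catalytic step from a racemic precursor, without a stoichiometric auxiliary or cryogenic carbenoids. On step economy for ring C it is stronger.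
- Against it: C2 is left as a lactol without ring B. An aryl nucleophile adding to the derived oxocarbenium ion would enter anti to the C3 benzyloxy group, which gives 2,3-trans. A4 carries a 2,6-disubstituted aryl group on its exocyclic carbon, which slows the addition. The stilbene is again postponed.
- Comparison: the chosen route spends stoichiometric diol but makes the hard C2 centre, with ring B on it, under reagent control.

**Alternative 3:** ring D is made last. A base-mediated intramolecular aldol reaction of the triketone A7 joins the C4-bound methylene carbon to the cinnamoyl carbonyl carbon, and dehydration with enolisation gives A8.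
- For it: the substitution pattern of ring D is fixed by the chain, its two phenols appear free, and no crowded C4–aryl bond has to be made with a 2,6-disubstituted aryl metal. On that point it is stronger.
- Against it: the carbon that must attack is the least acidic methylene of A7. O-cyclisation to pyranones and conjugate addition to the enone are open competing paths. A7 is a labile poly-β-carbonyl chain that must be built on a flavan already holding all three stereocentres, and the alternative does not say how those are made.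
- Comparison: the chosen route accepts the crowded C4 but solves the stereochemistry, which Alternative 3 leaves open.

Key step: step 8

## Route

Step 1
Reactants: 1 3,5-bis(benzyloxy)benzaldehyde
Product: 2 3,5-bis(benzyloxy)-2-bromobenzaldehyde
Conditions: NBS, MeCN, 0 °C → rt
Reagents that add atoms: N-bromosuccinimide, O=C1CCC(=O)N1Br
Why: Electrophilic aromatic bromination; the position ortho to one benzyloxy group and para to the other is the most reactive accessible site, as is usual for 3,5-dialkoxybenzaldehydes, and one equivalent of NBS limits over-bromination.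

Step 2
Reactants: 3 1,2-bis(benzyloxy)-4-(chloromethyl)benzene
Product: 4 diethyl [3,4-bis(benzyloxy)benzyl]phosphonate
Conditions: P(OEt)3 (neat), 140 °C
Reagents that add atoms: triethyl phosphite, CCOP(OCC)OCC
Why: Michaelis–Arbuzov reaction of a benzylic chloride; chloroethane distils off and drives the reaction.

Step 3
Reactants: 4 diethyl [3,4-bis(benzyloxy)benzyl]phosphonate; 2 3,5-bis(benzyloxy)-2-bromobenzaldehyde
Product: 5 (E)-1,5-bis(benzyloxy)-2-bromo-3-[2-(3,4-bis(benzyloxy)phenyl)ethenyl]benzene
Conditions: NaH, THF, 0 °C; then 2, 0 °C → rt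
Reagents that add atoms: none
Why: Horner–Wadsworth–Emmons olefination; the benzylic phosphonate anion adds reversibly, and elimination through the less crowded oxaphosphetane should give the (E)-stilbene.

Step 4
Reactants: 6 (1S,2S)-1,2-dicyclohexylethane-1,2-diol; 7 diisopropyl (dichloromethyl)boronate
Product: 8 (4S,5S)-4,5-dicyclohexyl-2-(dichloromethyl)-1,3,2-dioxaborolane
Conditions: pentane, rt; propan-2-ol removed under vacuum
Reagents that add atoms: none
Why: Transesterification of a boronic ester, driven by the five-membered chelate and by removal of the volatile alcohol.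

Step 5
Reactants: 9 3-bromo-4-iodophenol
Product: 10 4-(benzyloxy)-2-bromo-1-iodobenzene
Conditions: BnBr, K2CO3, DMF, rt
Reagents that add atoms: benzyl bromide, BrCc1ccccc1
Why: Williamson ether synthesis on a phenol; the aryl halides are inert under these conditions.

Step 6
Reactants: 5 (E)-1,5-bis(benzyloxy)-2-bromo-3-[2-(3,4-bis(benzyloxy)phenyl)ethenyl]benzene; 8 (4S,5S)-4,5-dicyclohexyl-2-(dichloromethyl)-1,3,2-dioxaborolane; 10 4-(benzyloxy)-2-bromo-1-iodobenzene
Product: 14 (4S,5S)-4,5-dicyclohexyl-2-[(S)-(ArA)(ArD)methyl]-1,3,2-dioxaborolane, via aryllithium 11 (not isolated), via α-chloro benzylic boronic ester 12 (not isolated), via aryl Grignard reagent 13 (not isolated)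
Conditions: 5, n-BuLi, THF, −78 °C; 8, −78 °C; ZnCl2, −78 → 0 °C; then 13 (from 10, iPrMgCl·LiCl, THF, −40 °C; 3 equiv, part is taken up by zinc), −78 → 0 °C
Reagents that add atoms: none
Why: Br/Li exchange on 5 is faster than any addition to the stilbene at −78 °C, and aryllithium 11 adds to the boron of 8 to give the same ate complex that LiCHCl2 would give with the ring-D boronic ester; the ZnCl2-assisted 1,2-shift of ring D (Matteson homologation) expels the chloride selected by the (S,S)-diol and should give the (R)-chloride 12. Grignard reagent 13, made by I/Mg exchange below the temperature at which an ortho-bromoaryl magnesium species loses magnesium halide, binds boron, and ring A migrates antiperiplanar to chloride with inversion, which sets C4 as in the target. The electron-rich benzylic chloride 12 is consumed in the flask where it forms, which limits its time for ionisation or chloride exchange.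

Step 7
Reactants: 14 (4S,5S)-4,5-dicyclohexyl-2-[(S)-(ArA)(ArD)methyl]-1,3,2-dioxaborolane
Product: 16 (4S,5S)-2-[(1S,2S)-1-(benzyloxy)-2-(ArA)-2-(ArD)ethyl]-4,5-dicyclohexyl-1,3,2-dioxaborolane, via α-chloro boronic ester 15 (not isolated)
Conditions: CH2Cl2, n-BuLi, THF, −100 °C; 14; ZnCl2, −100 °C → rt; zinc salts washed out (aq. NH4Cl/pentane), crude 15 used at once; BnOLi (BnOH, n-BuLi), THF, 0 °C → rt
Reagents that add atoms: dichloromethane (as LiCHCl2), ClCCl; benzyl alcohol (as BnOLi), OCc1ccccc1
Why: Matteson asymmetric homologation followed by alkoxide displacement; LiCHCl2 is preformed so that no alkyllithium meets the aryl bromide, C4 migrates from boron to carbon with retention, and the (S,S)-diol should make C3 the (R)-chloride. Benzyloxide then binds boron and shifts to C3 with inversion, which places the C3 oxygen and C4 as in the target.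

Step 8
Reactants: 16 (4S,5S)-2-[(1S,2S)-1-(benzyloxy)-2-(ArA)-2-(ArD)ethyl]-4,5-dicyclohexyl-1,3,2-dioxaborolane; 17 1-(benzyloxy)-4-bromobenzene
Product: 20 (4S,5S)-2-[(1R,2S,3S)-2-(benzyloxy)-1-[4-(benzyloxy)phenyl]-3-(ArA)-3-(ArD)propyl]-4,5-dicyclohexyl-1,3,2-dioxaborolane, via α-chloro boronic ester 18 (not isolated), via aryl Grignard reagent 19 (not isolated)
Conditions: CH2Cl2, n-BuLi, THF, −100 °C; 16; ZnCl2 (3 equiv), −100 °C → rt; zinc salts washed out (aq. NH4Cl/pentane), crude 18 used at once; 19 (from 17, Mg, THF), THF, −78 °C → rt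
Reagents that add atoms: dichloromethane (as LiCHCl2), ClCCl
Why: LiCHCl2, preformed at −100 °C, adds to the boron of 16 to give a tetracoordinate ate complex; ZnCl2 binds one dioxaborolane oxygen and one chloride, and C3 shifts from boron to the carbenoid carbon with retention while that chloride leaves, which forms C2–C3 and gives 18. The closest known reaction is the Matteson asymmetric homologation of an α-alkoxy boronic ester of a C2-symmetric diol, followed by Grignard displacement of the α-chloride. Which of the two diastereotopic chlorides leaves is decided by the (S,S)-diol and not by C3 or C4, so C2 is first an (R)-chloride. Grignard reagent 19 then adds to boron and the 4-benzyloxyphenyl group migrates antiperiplanar to the C2–Cl bond, so C2 is inverted and boron ends up syn to the C3 oxygen in the open chain, which becomes 2,3-cis on ring closure. No ring is closed in this step. The step needs reagent control over a substrate that already has two stereocentres, migration of carbon and not of a ring oxygen, and no loss of the β-benzyloxy group. These are secured by the diol with ZnCl2 in the first stage, by the high migratory aptitude of an electron-rich aryl group, and by removing the zinc salts and keeping the temperature low in the Grignard stage. The aryl bromide of ring A survives because no alkyllithium is free when 16 is added and an aryl Grignard reagent does not exchange with an aryl bromide under these conditions.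

Step 9
Reactants: 20 (4S,5S)-2-[(1R,2S,3S)-2-(benzyloxy)-1-[4-(benzyloxy)phenyl]-3-(ArA)-3-(ArD)propyl]-4,5-dicyclohexyl-1,3,2-dioxaborolane
Product: 21 (1R,2R,3S)-2-(benzyloxy)-1-[4-(benzyloxy)phenyl]-3-(ArA)-3-(ArD)propan-1-ol
Conditions: H2O2 (30 %), NaOH (aq), THF, 0 °C → rt
Reagents that add atoms: hydrogen peroxide, OO
Why: Oxidation of a secondary boronic ester; hydroperoxide adds to boron and C2 shifts from boron to oxygen with retention. The nucleophilic oxidant leaves the stilbene alone, and the shift should be faster than loss of the β-benzyloxy group.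

Step 10
Reactants: 21 (1R,2R,3S)-2-(benzyloxy)-1-[4-(benzyloxy)phenyl]-3-(ArA)-3-(ArD)propan-1-ol
Product: 22 (2R,3R,4R)-3,7-bis(benzyloxy)-2-[4-(benzyloxy)phenyl]-4-(ArD)chromane
Conditions: CuI (20 mol %), 3,4,7,8-tetramethyl-1,10-phenanthroline (40 mol %), Cs2CO3, toluene, 110 °C
Reagents that add atoms: none
Why: Intramolecular Ullmann-type C–O coupling; the monovalent copper alkoxide inserts into the aryl C–Br bond and a six-membered ring forms through O1–C8a. No bond to a stereocentre is broken, so C2, C3 and C4 are carried over unchanged.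

Step 11
Reactants: 22 (2R,3R,4R)-3,7-bis(benzyloxy)-2-[4-(benzyloxy)phenyl]-4-(ArD)chromane
Product: 23 (2R,3R,4R)-4-{2-[(E)-2-(3,4-dihydroxyphenyl)ethenyl]-4,6-dihydroxyphenyl}-2-(4-hydroxyphenyl)chromane-3,7-diol
Conditions: BCl3, C6HMe5, CH2Cl2, −78 → −40 °C; MeOH quench
Reagents that add atoms: none
Why: Lewis-acid debenzylation with a non-basic cation trap; BCl3 activates each ether oxygen and the benzyl group is passed to pentamethylbenzene, so no benzyl cation reaches the phenol rings or the stilbene. No hydrogen is used, so the alkene is kept, and the low temperature is meant to spare the O1–C2 bond.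

## Compound list

1 | 3,5-bis(benzyloxy)benzaldehyde | O=Cc1cc(OCc2ccccc2)cc(OCc2ccccc2)c1 | starting material
2 | 3,5-bis(benzyloxy)-2-bromobenzaldehyde | O=Cc1cc(OCc2ccccc2)cc(OCc2ccccc2)c1Br | intermediate
3 | 1,2-bis(benzyloxy)-4-(chloromethyl)benzene | ClCc1ccc(OCc2ccccc2)c(OCc2ccccc2)c1 | starting material
4 | diethyl [3,4-bis(benzyloxy)benzyl]phosphonate | CCOP(=O)(OCC)Cc1ccc(OCc2ccccc2)c(OCc2ccccc2)c1 | intermediate
5 | (E)-1,5-bis(benzyloxy)-2-bromo-3-[2-(3,4-bis(benzyloxy)phenyl)ethenyl]benzene | Brc1c(OCc2ccccc2)cc(OCc2ccccc2)cc1/C=C/c1ccc(OCc2ccccc2)c(OCc2ccccc2)c1 | intermediate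
6 | (1S,2S)-1,2-dicyclohexylethane-1,2-diol | O[C@@H](C1CCCCC1)[C@@H](O)C1CCCCC1 | starting material
7 | diisopropyl (dichloromethyl)boronate | CC(C)OB(OC(C)C)C(Cl)Cl | starting material
8 | (4S,5S)-4,5-dicyclohexyl-2-(dichloromethyl)-1,3,2-dioxaborolane | ClC(Cl)B1O[C@@H](C2CCCCC2)[C@H](C2CCCCC2)O1 | intermediate
9 | 3-bromo-4-iodophenol | Oc1ccc(I)c(Br)c1 | starting material
10 | 4-(benzyloxy)-2-bromo-1-iodobenzene | Ic1ccc(OCc2ccccc2)cc1Br | intermediate
11 | ArD–Li, the aryllithium formed from 5 by Br/Li exchange | [Li]c1c(OCc2ccccc2)cc(OCc2ccccc2)cc1/C=C/c1ccc(OCc2ccccc2)c(OCc2ccccc2)c1 | intermediate (not isolated)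
12 | (4S,5S)-2-[(R)-chloro(ArD)methyl]-4,5-dicyclohexyl-1,3,2-dioxaborolane | Cl[C@@H](c1c(OCc2ccccc2)cc(OCc2ccccc2)cc1/C=C/c1ccc(OCc2ccccc2)c(OCc2ccccc2)c1)B1O[C@@H](C2CCCCC2)[C@H](C2CCCCC2)O1 | intermediate (not isolated)
13 | [4-(benzyloxy)-2-bromophenyl]magnesium chloride | Cl[Mg]c1ccc(OCc2ccccc2)cc1Br | intermediate (not isolated)
14 | (4S,5S)-4,5-dicyclohexyl-2-[(S)-(ArA)(ArD)methyl]-1,3,2-dioxaborolane | B1([C@H](c2ccc(OCc3ccccc3)cc2Br)c2c(OCc3ccccc3)cc(OCc3ccccc3)cc2/C=C/c2ccc(OCc3ccccc3)c(OCc3ccccc3)c2)O[C@@H](C2CCCCC2)[C@H](C2CCCCC2)O1 | intermediate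
15 | (4S,5S)-2-[(1R,2S)-1-chloro-2-(ArA)-2-(ArD)ethyl]-4,5-dicyclohexyl-1,3,2-dioxaborolane | Cl[C@@H]([C@H](c1ccc(OCc2ccccc2)cc1Br)c1c(OCc2ccccc2)cc(OCc2ccccc2)cc1/C=C/c1ccc(OCc2ccccc2)c(OCc2ccccc2)c1)B1O[C@@H](C2CCCCC2)[C@H](C2CCCCC2)O1 | intermediate (not isolated)
16 | (4S,5S)-2-[(1S,2S)-1-(benzyloxy)-2-(ArA)-2-(ArD)ethyl]-4,5-dicyclohexyl-1,3,2-dioxaborolane (precursor of the key step) | B1([C@H](OCc2ccccc2)[C@H](c3ccc(OCc4ccccc4)cc3Br)c3c(OCc4ccccc4)cc(OCc4ccccc4)cc3/C=C/c3ccc(OCc4ccccc4)c(OCc4ccccc4)c3)O[C@@H](C2CCCCC2)[C@H](C2CCCCC2)O1 | intermediate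
17 | 1-(benzyloxy)-4-bromobenzene | Brc1ccc(OCc2ccccc2)cc1 | starting material
18 | (4S,5S)-2-[(1R,2R,3S)-2-(benzyloxy)-1-chloro-3-(ArA)-3-(ArD)propyl]-4,5-dicyclohexyl-1,3,2-dioxaborolane | Cl[C@@H]([C@H](OCc1ccccc1)[C@H](c1ccc(OCc2ccccc2)cc1Br)c1c(OCc2ccccc2)cc(OCc2ccccc2)cc1/C=C/c1ccc(OCc2ccccc2)c(OCc2ccccc2)c1)B1O[C@@H](C2CCCCC2)[C@H](C2CCCCC2)O1 | intermediate (not isolated)
19 | [4-(benzyloxy)phenyl]magnesium bromide | Br[Mg]c1ccc(OCc2ccccc2)cc1 | intermediate (not isolated)
20 | (4S,5S)-2-[(1R,2S,3S)-2-(benzyloxy)-1-[4-(benzyloxy)phenyl]-3-(ArA)-3-(ArD)propyl]-4,5-dicyclohexyl-1,3,2-dioxaborolane (product of the key step) | B1([C@H](c2ccc(OCc3ccccc3)cc2)[C@H](OCc2ccccc2)[C@H](c3ccc(OCc4ccccc4)cc3Br)c3c(OCc4ccccc4)cc(OCc4ccccc4)cc3/C=C/c3ccc(OCc4ccccc4)c(OCc4ccccc4)c3)O[C@@H](C2CCCCC2)[C@H](C2CCCCC2)O1 | intermediate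
21 | (1R,2R,3S)-2-(benzyloxy)-1-[4-(benzyloxy)phenyl]-3-(ArA)-3-(ArD)propan-1-ol | O[C@H](c1ccc(OCc2ccccc2)cc1)[C@H](OCc1ccccc1)[C@H](c1ccc(OCc2ccccc2)cc1Br)c1c(OCc2ccccc2)cc(OCc2ccccc2)cc1/C=C/c1ccc(OCc2ccccc2)c(OCc2ccccc2)c1 | intermediate
22 | (2R,3R,4R)-3,7-bis(benzyloxy)-2-[4-(benzyloxy)phenyl]-4-(ArD)chromane | c1ccccc1COc1ccc([C@H]2Oc3cc(OCc4ccccc4)ccc3[C@H](c3c(OCc4ccccc4)cc(OCc4ccccc4)cc3/C=C/c3ccc(OCc4ccccc4)c(OCc4ccccc4)c3)[C@H]2OCc2ccccc2)cc1 | intermediate
23 | (2R,3R,4R)-4-{2-[(E)-2-(3,4-dihydroxyphenyl)ethenyl]-4,6-dihydroxyphenyl}-2-(4-hydroxyphenyl)chromane-3,7-diol | Oc1ccc([C@H]2Oc3cc(O)ccc3[C@H](c3c(O)cc(O)cc3/C=C/c3ccc(O)c(O)c3)[C@H]2O)cc1 | target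

## Step count and least certain steps

Total: 11 steps. Longest linear sequence: 8 steps (steps 1, 3, 6, 7, 8, 9, 10 and 11, from 1).

**Step 8 (key step).**
- Risk: insertion of LiCHCl2 may be slow at a boron flanked by the C3 ether and the diarylmethyl group, so that the carbenoid decays first. In the Grignard stage, the aryl ate complex may lose benzyloxide from the β-carbon (boron–oxygen elimination), or a ring oxygen may migrate in place of the aryl group.
- Fallback: this sets out from 18 and returns at 21, so it also replaces step 9. Crude 18 is oxidised with H2O2 at pH 8 (NaHCO3 buffer, THF, 0 °C) to (2R,3S)-2-(benzyloxy)-3-(ArA)-3-(ArD)propanal F1. Grignard reagent 19 is then added to F1 in CH2Cl2/Et2O with MgBr2·OEt2 at −78 °C. Magnesium chelated between the aldehyde oxygen and the C3 ether oxygen directs the aryl group to the face away from the diarylmethyl group, which should give the syn alcohol 21. C2 is then set by the substrate and not by the diol, and no aryl ate complex with a β-leaving group is involved.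

**Step 6.**
- Risk: loss of configuration at C4. Chloride 12 has alkoxy groups ortho and para to the benzylic carbon and can ionise (helped by zinc) or exchange chloride before the Grignard reagent traps it. The second ate complex is also crowded.
- Fallback: the roles of the rings are exchanged, which requires the mirror-image diol for this one cycle, and the diol is swapped afterwards. It sets out from 13 and 11 and returns at 14. Reagent 13 is quenched with B(OMe)3 and worked up with acid to [4-(benzyloxy)-2-bromophenyl]boronic acid F2. F2 is condensed with (1R,2R)-1,2-dicyclohexylethane-1,2-diol to 2-(ArA)-(4R,5R)-4,5-dicyclohexyl-1,3,2-dioxaborolane F3. LiCHCl2/ZnCl2 then gives (4R,5R)-2-[(S)-chloro(ArA)methyl]-4,5-dicyclohexyl-1,3,2-dioxaborolane F4. F4 ionises less easily than 12 because it has one para donor and an ortho bromine. Aryllithium 11 is added at −78 °C; ring D migrates with inversion and gives (4R,5R)-4,5-dicyclohexyl-2-[(S)-(ArA)(ArD)methyl]-1,3,2-dioxaborolane F5, with C4 arranged as in 14. KHF2 in MeOH/H2O frees the diol and gives potassium (S)-[(ArA)(ArD)methyl]trifluoroborate F6. Me3SiCl with diol 6 in MeCN re-esterifies boron to 14.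

**Step 10.**
- Risk: slow insertion of copper into the hindered, electron-rich C–Br bond, so that oxidation of the benzylic alkoxide to the ketone or loss of bromine competes at 110 °C.
- Fallback: the polarity of the aryl partner is reversed. It sets out from 21 and returns at 22. Miyaura borylation (Pd(dppf)Cl2, bis(pinacolato)diboron, KOAc, dioxane, 90 °C) gives (1R,2R,3R)-2-(benzyloxy)-1-[4-(benzyloxy)phenyl]-3-[4-(benzyloxy)-2-(4,4,5,5-tetramethyl-1,3,2-dioxaborolan-2-yl)phenyl]-3-(ArD)propan-1-ol F7. An intramolecular Chan–Lam etherification (Cu(OAc)2, pyridine, 4 Å sieves, air, CH2Cl2, rt) then closes O1–C8a under oxidative divalent-copper conditions at room temperature.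

**Step 11.**
- Risk: the secondary benzyl ether at C3, flanked by C2 and C4, may be cleaved more slowly than the six aryl ethers. Warming to remove it would favour ionisation of the O1–C2 bond (ring opening, epimerisation at C2) and electrophilic attack on the stilbene.
- Fallback: the C3 oxygen is carried as a 4-methoxybenzyl ether, which ionises at −78 °C. It sets out from 14 and returns at 23.
 - 14 is homologated to 15 as in step 7, and 15 is treated with lithium 4-methoxybenzyl oxide (from 4-methoxybenzyl alcohol and n-BuLi) to give (4S,5S)-4,5-dicyclohexyl-2-[(1S,2S)-1-(4-methoxybenzyloxy)-2-(ArA)-2-(ArD)ethyl]-1,3,2-dioxaborolane F8.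
 - The key step is run on F8: LiCHCl2/ZnCl2 gives (4S,5S)-2-[(1R,2R,3S)-1-chloro-2-(4-methoxybenzyloxy)-3-(ArA)-3-(ArD)propyl]-4,5-dicyclohexyl-1,3,2-dioxaborolane F9, and reagent 19 gives (4S,5S)-2-[(1R,2S,3S)-1-[4-(benzyloxy)phenyl]-2-(4-methoxybenzyloxy)-3-(ArA)-3-(ArD)propyl]-4,5-dicyclohexyl-1,3,2-dioxaborolane F10.
 - H2O2/NaOH gives (1R,2R,3S)-1-[4-(benzyloxy)phenyl]-2-(4-methoxybenzyloxy)-3-(ArA)-3-(ArD)propan-1-ol F11.
 - The CuI-catalysed closure gives (2R,3R,4R)-7-(benzyloxy)-2-[4-(benzyloxy)phenyl]-3-(4-methoxybenzyloxy)-4-(ArD)chromane F12.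
 - BCl3 with pentamethylbenzene, held at −78 °C, then gives 23.

## Further compounds

F1 | step 8 | (2R,3S)-2-(benzyloxy)-3-(ArA)-3-(ArD)propanal | O=C[C@H](OCc1ccccc1)[C@H](c1ccc(OCc2ccccc2)cc1Br)c1c(OCc2ccccc2)cc(OCc2ccccc2)cc1/C=C/c1ccc(OCc2ccccc2)c(OCc2ccccc2)c1
F2 | step 6 | [4-(benzyloxy)-2-bromophenyl]boronic acid | OB(O)c1ccc(OCc2ccccc2)cc1Br
F3 | step 6 | 2-[4-(benzyloxy)-2-bromophenyl]-(4R,5R)-4,5-dicyclohexyl-1,3,2-dioxaborolane | Brc1cc(OCc2ccccc2)ccc1B1O[C@H](C2CCCCC2)[C@@H](C2CCCCC2)O1
F4 | step 6 | (4R,5R)-2-[(S)-chloro(ArA)methyl]-4,5-dicyclohexyl-1,3,2-dioxaborolane | Cl[C@H](c1ccc(OCc2ccccc2)cc1Br)B1O[C@H](C2CCCCC2)[C@@H](C2CCCCC2)O1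
F5 | step 6 | (4R,5R)-4,5-dicyclohexyl-2-[(S)-(ArA)(ArD)methyl]-1,3,2-dioxaborolane | B1([C@H](c2ccc(OCc3ccccc3)cc2Br)c2c(OCc3ccccc3)cc(OCc3ccccc3)cc2/C=C/c2ccc(OCc3ccccc3)c(OCc3ccccc3)c2)O[C@H](C2CCCCC2)[C@@H](C2CCCCC2)O1
F6 | step 6 | potassium (S)-[(ArA)(ArD)methyl]trifluoroborate | [K+].F[B-](F)(F)[C@H](c1ccc(OCc2ccccc2)cc1Br)c1c(OCc2ccccc2)cc(OCc2ccccc2)cc1/C=C/c1ccc(OCc2ccccc2)c(OCc2ccccc2)c1
F7 | step 10 | (1R,2R,3R)-2-(benzyloxy)-1-[4-(benzyloxy)phenyl]-3-[4-(benzyloxy)-2-(4,4,5,5-tetramethyl-1,3,2-dioxaborolan-2-yl)phenyl]-3-(ArD)propan-1-ol | O[C@H](c1ccc(OCc2ccccc2)cc1)[C@H](OCc1ccccc1)[C@H](c1ccc(OCc2ccccc2)cc1B1OC(C)(C)C(C)(C)O1)c1c(OCc2ccccc2)cc(OCc2ccccc2)cc1/C=C/c1ccc(OCc2ccccc2)c(OCc2ccccc2)c1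
F8 | step 11 | (4S,5S)-4,5-dicyclohexyl-2-[(1S,2S)-1-(4-methoxybenzyloxy)-2-(ArA)-2-(ArD)ethyl]-1,3,2-dioxaborolane | B1([C@H](OCc2ccc(OC)cc2)[C@H](c3ccc(OCc4ccccc4)cc3Br)c3c(OCc4ccccc4)cc(OCc4ccccc4)cc3/C=C/c3ccc(OCc4ccccc4)c(OCc4ccccc4)c3)O[C@@H](C2CCCCC2)[C@H](C2CCCCC2)O1
F9 | step 11 | (4S,5S)-2-[(1R,2R,3S)-1-chloro-2-(4-methoxybenzyloxy)-3-(ArA)-3-(ArD)propyl]-4,5-dicyclohexyl-1,3,2-dioxaborolane | Cl[C@@H]([C@H](OCc1ccc(OC)cc1)[C@H](c1ccc(OCc2ccccc2)cc1Br)c1c(OCc2ccccc2)cc(OCc2ccccc2)cc1/C=C/c1ccc(OCc2ccccc2)c(OCc2ccccc2)c1)B1O[C@@H](C2CCCCC2)[C@H](C2CCCCC2)O1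
F10 | step 11 | (4S,5S)-2-[(1R,2S,3S)-1-[4-(benzyloxy)phenyl]-2-(4-methoxybenzyloxy)-3-(ArA)-3-(ArD)propyl]-4,5-dicyclohexyl-1,3,2-dioxaborolane | B1([C@H](c2ccc(OCc3ccccc3)cc2)[C@H](OCc2ccc(OC)cc2)[C@H](c3ccc(OCc4ccccc4)cc3Br)c3c(OCc4ccccc4)cc(OCc4ccccc4)cc3/C=C/c3ccc(OCc4ccccc4)c(OCc4ccccc4)c3)O[C@@H](C2CCCCC2)[C@H](C2CCCCC2)O1
F11 | step 11 | (1R,2R,3S)-1-[4-(benzyloxy)phenyl]-2-(4-methoxybenzyloxy)-3-(ArA)-3-(ArD)propan-1-ol | O[C@H](c1ccc(OCc2ccccc2)cc1)[C@H](OCc1ccc(OC)cc1)[C@H](c1ccc(OCc2ccccc2)cc1Br)c1c(OCc2ccccc2)cc(OCc2ccccc2)cc1/C=C/c1ccc(OCc2ccccc2)c(OCc2ccccc2)c1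
F12 | step 11 | (2R,3R,4R)-7-(benzyloxy)-2-[4-(benzyloxy)phenyl]-3-(4-methoxybenzyloxy)-4-(ArD)chromane | c1ccccc1COc1ccc([C@H]2Oc3cc(OCc4ccccc4)ccc3[C@H](c3c(OCc4ccccc4)cc(OCc4ccccc4)cc3/C=C/c3ccc(OCc4ccccc4)c(OCc4ccccc4)c3)[C@H]2OCc2ccc(OC)cc2)cc1
A1 | alternative 1 | (R)-6-(benzyloxy)-3-[2,4-bis(benzyloxy)-6-bromophenyl]indan-1-one | O=C1C[C@@H](c2c(OCc3ccccc3)cc(OCc3ccccc3)cc2Br)c2ccc(OCc3ccccc3)cc21
A2 | alternative 1 | (R)-7-(benzyloxy)-4-[2,4-bis(benzyloxy)-6-bromophenyl]-3,4-dihydrocoumarin | O=C1C[C@@H](c2c(OCc3ccccc3)cc(OCc3ccccc3)cc2Br)c2ccc(OCc3ccccc3)cc2O1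
A3 | alternative 2 | racemic 5-(benzyloxy)-2-{[2,4-bis(benzyloxy)-6-bromophenyl](4-methylphenylsulfonyl)methyl}phenol | Oc1cc(OCc2ccccc2)ccc1C(c1c(OCc2ccccc2)cc(OCc2ccccc2)cc1Br)S(=O)(=O)c1ccc(C)cc1
A4 | alternative 2 | 3-(benzyloxy)-6-{[2,4-bis(benzyloxy)-6-bromophenyl]methylidene}cyclohexa-2,4-dien-1-one | O=C1C=C(OCc2ccccc2)C=CC1=Cc1c(OCc2ccccc2)cc(OCc2ccccc2)cc1Br
A5 | alternative 2 | 2-(benzyloxy)acetaldehyde | O=CCOCc1ccccc1
A6 | alternative 2 | 3,4-trans 3,7-bis(benzyloxy)-4-[2,4-bis(benzyloxy)-6-bromophenyl]chroman-2-ol (anomeric mixture) | OC1Oc2cc(OCc3ccccc3)ccc2[C@H](c2c(OCc3ccccc3)cc(OCc3ccccc3)cc2Br)[C@H]1OCc1ccccc1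
A7 | alternative 3 | (E)-8-[3,4-bis(benzyloxy)phenyl]-1-{3,7-bis(benzyloxy)-2-[4-(benzyloxy)phenyl]chroman-4-yl}oct-7-ene-2,4,6-trione, ring C configured as in 22 | c1ccccc1COc1ccc([C@H]2Oc3cc(OCc4ccccc4)ccc3[C@H](CC(=O)CC(=O)CC(=O)/C=C/c3ccc(OCc4ccccc4)c(OCc4ccccc4)c3)[C@H]2OCc2ccccc2)cc1
A8 | alternative 3 | penta-O-benzyl ether of 23 with the two ring-D phenols free | c1ccccc1COc1ccc([C@H]2Oc3cc(OCc4ccccc4)ccc3[C@H](c3c(O)cc(O)cc3/C=C/c3ccc(OCc4ccccc4)c(OCc4ccccc4)c3)[C@H]2OCc2ccccc2)cc1
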